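The numbers in the tables are simulated from invented constants, noise included.

Friday's flask first: from 30.0 min on, its starting material reads 40%, 33% and 37%, with a mean of 36.7%. With a scatter of 2 percentage points, these readings show a slowing but prove no stop, so the target at 1.0 h is reckoned at about 63.3%, an estimate that a slow further fall of the starting material would put too low.

| flask | starting material | partner | second substrate | free catalyst | remark | time |
|---|---|---|---|---|---|---|
| Friday's | 1 M | 1.5 M | 1 M | 1 mM | the very flask that is asked about, followed so far |  |
| Thursday's | 1 M | 1 M | 1 M | 1 mM | run made earlier |  |
| flask | 1.0 M | 1.50 M | 1.00 M | 1.0 mM |  | 1.0 h |

- Friday's (time / min: target / %, starting material / %): 5.00: 31, 70; 15.0: 53, 53; 30.0: 62, 40; 40.0: 59, 33; 60.0: 64, 37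
- Thursday's (time / s: target / %, starting material / %): 25.0: 3, 96; 50.0: 7, 94; 80.0: 9, 90; 90.0: 10, 93; 120: 11, 91

(each reading ± 2 percentage points)

- amber: change nothing and wait 2.0 h more
- blue: at 1.0 h add free catalyst, 50.0% of the amount charged, then wait 2.0 h
- grey: at 1.0 h take out 90% of the target then present, then wait 2.0 h

- target, in percent of the starting material first charged, at 1.0 h
- what to do for the largest gain in target; "none" if nothing gains more than 2 percentage points (amber / blue / grey / none)
- target present, with what was taken out counted in, in percent of the starting material first charged, after amber
- target present, with what was taken out counted in, in percent of the starting material first charged, after blue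

- what is taken out of target is counted as made
- the numbers in the tables scatter by 2 percentage points (one standard deviation)
- additions bring no volume worth counting

Two different stops could lie behind this slowing, and each is the zero of the other's scale. At an equilibrium, blue gains nothing and taking out target gains. With free catalyst lost (catalyst deactivation), grey gains nothing beyond amber and added catalyst gains. The readings do not separate the two, so the next move is a bet, and it needs a price.

The price is the reach, the natural logarithm of c(starting material) charged over the mean c(starting material) of those last readings, taken as if Friday's flask had stopped there, here 1.00. If free catalyst decays at a fixed first-order rate and c(partner) is taken as roughly constant, the reach is proportional to the catalyst charged. Blue's addition then buys half a reach on the starting material still present, which leaves 22.2% and gives 77.8% target, a gain of 14 points against a margin of 2 points. On that reckoning the catalyst goes in: blue is the commitment, as a judgement and not a reading.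

The forecast gives 63% now, 63% after amber and 64% after blue, and chooses grey, holding that “waiting or adding catalyst gains nothing”.

The flask holds 67.9% target at 1.0 h, amber brings 71.2% and blue 81.0%, against the 77.8% reckoned from the reach. So blue gains most, 13 points against 3.3 points for amber and 3.3 points for grey. At 60.0 min this flask has 10.1% free catalyst and 89.9% spent catalyst.

    second substrate + partner + free catalyst → free catalyst + second product (k = 33.0 L² mol⁻² min⁻¹)
    starting material + free catalyst → spent catalyst (k = 0.0870 L mol⁻¹ min⁻¹)
    starting material + partner + free catalyst → free catalyst + target (k = 75.0 L² mol⁻² min⁻¹)

The neighbour flask charged with 2.5 × 10⁻⁴ M free catalyst, a quarter of the recipe's amount with all else held, is reckoned at a reach of 0.251, which leaves 77.8% starting material. That flask shows 72.7% starting material and 27.3% target at 60.0 min, with free catalyst at 1.71%.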